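**Strategy.** The tetra-ortho-substituted C8–C8'' axis links two rings A whose oxygens at C5 and C7 are meta to each other. Each ring A is therefore read as an enolized 1,3-dione grown on ring C: C5 from an ester on C4a, C6 and C7 from an acetonyl ketone, and C8 from an sp3 carbon, so the axis becomes an ordinary sp3–sp3 bond made by alkylating a ketone enolate with its own α-bromo derivative. One base treatment then forms C5–C6 and C5''–C6'' by twofold intramolecular Claisen condensation, closes both rings A and aromatizes them. The precursor is a 3,4-bis(pyranonyl)hexane-2,5-dione whose 6-aryl-4-pyranones each carry a methyl ester at C3, next to the side chain.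

Key step: step 6

Remark on the chemistry: the target is drawn without a descriptor for the C8–C8'' axis and has no stereocentre, so the route aims at the racemic atropisomer mixture.

Design note: the precursor keeps methyl esters, so methoxide is the only leaving group and the only nucleophile released. It keeps benzyl ethers on the 4'-oxygens, which are inert to amide bases and to N-bromosuccinimide in the dark and are removed last. It is used as the meso/racemic mixture and is not stored, because a 1,4-diketone with acidic C–H is prone to furan or cyclopentenone formation.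

**Step 1**
Reactants: 1 1-(benzyloxy)-4-ethynylbenzene
Product: 2 3-[4-(benzyloxy)phenyl]prop-2-ynoic acid
Conditions: n-BuLi (1.05 equiv), THF, −78 °C; CO2 (g), −78 °C to rt; 1 M HCl
Reagents that add atoms: carbon dioxide, O=C=O
Why: Lithiation of the terminal alkyne and carboxylation of the lithium acetylide is the standard preparation of arylpropiolic acids, and the benzyl ether is inert to one equivalent of n-BuLi at −78 °C.

**Step 2**
Reactants: 2 3-[4-(benzyloxy)phenyl]prop-2-ynoic acid; 3 methyl acetoacetate
Product: 6 methyl 6-[4-(benzyloxy)phenyl]-2-methyl-4-oxo-4H-pyran-3-carboxylate, via acyl chloride 4 (not isolated), via alkynyl tricarbonyl 5 (not isolated)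
Conditions: (COCl)2, cat. DMF, CH2Cl2, 0 °C to rt, volatiles removed; 3 (1.1 equiv), MgCl2 (1.1 equiv), pyridine (2.2 equiv), CH2Cl2, 0 °C to rt; 1 M HCl wash; Et3N (0.2 equiv), CH2Cl2, rt
Reagents that add atoms: none
Why: The acid chloride C-acylates the magnesium chelate of 3 (soft enolization), and in tricarbonyl 5 the enol oxygen of the acetyl group adds to the β-carbon of the ynone in a 6-endo-dig oxa-Michael addition, the classical γ-pyrone synthesis from 1,3-dicarbonyl compounds and arylpropioloyl chlorides; the ketone oxygen, not the ester oxygen, closes the ring, which places methyl at C2 and the ester at C3.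

**Step 3**
Reactants: 6 methyl 6-[4-(benzyloxy)phenyl]-2-methyl-4-oxo-4H-pyran-3-carboxylate; 7 N-methoxy-N-methylacetamide
Product: 8 methyl 6-[4-(benzyloxy)phenyl]-4-oxo-2-(2-oxopropyl)-4H-pyran-3-carboxylate
Conditions: LiN(SiMe3)2 (1.15 equiv), THF, −78 °C; 7 (1.3 equiv), −78 to −20 °C; poured into cold 1 M HCl
Reagents that add atoms: none
Why: Lateral (vinylogous) deprotonation of the 2-methyl group gives a dienolate that is C-acylated at the exocyclic carbon in a Weinreb ketone synthesis; the chelated tetrahedral adduct releases the ketone only in the acidic quench, so the acetonyl ester never meets base and cannot cyclize early.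

**Step 4**
Reactants: 8 methyl 6-[4-(benzyloxy)phenyl]-4-oxo-2-(2-oxopropyl)-4H-pyran-3-carboxylate
Product: 9 methyl 6-[4-(benzyloxy)phenyl]-2-(1-bromo-2-oxopropyl)-4-oxo-4H-pyran-3-carboxylate (racemic)
Conditions: NBS (1.0 equiv), CH2Cl2, 0 °C, dark; aq. Na2S2O3 wash; short silica plug, used at once
Reagents that add atoms: N-bromosuccinimide, O=C1CCC(=O)N1Br
Why: Electrophilic α-bromination of an active methylene ketone through its enol: the CH2 between the ketone and C2 of the pyranone is by far the most enolizable position, one equivalent of reagent limits dibromination, and exclusion of light spares the benzylic C–H bonds; the new stereocentre forms as the racemate and is lost later.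

**Step 5**
Reactants: 8 methyl 6-[4-(benzyloxy)phenyl]-4-oxo-2-(2-oxopropyl)-4H-pyran-3-carboxylate; 9 methyl 6-[4-(benzyloxy)phenyl]-2-(1-bromo-2-oxopropyl)-4-oxo-4H-pyran-3-carboxylate
Product: 10 dimethyl 2,2'-(2,5-dioxohexane-3,4-diyl)bis{6-[4-(benzyloxy)phenyl]-4-oxo-4H-pyran-3-carboxylate} (meso/racemic mixture)
Conditions: 8, NaN(SiMe3)2 (1.0 equiv), THF, −78 °C; 9 (1.0 equiv) in THF, −78 to 0 °C; aq. NH4Cl; used without storage
Reagents that add atoms: none
Why: Alkylation of a stabilized sodium enolate by an α-bromo ketone, the classical route to 1,4-diketones and to 2,3-diacylsuccinates from metalated and α-halogenated 1,3-dicarbonyl compounds; since nucleophile and electrophile share one skeleton, bromine transfer between them only exchanges their roles and every C–C bond-forming path leads to 10, while the two new stereocentres (C8, C8'') form without control, which is harmless because both disappear in step 6.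

**Step 6**
Reactants: 10 dimethyl 2,2'-(2,5-dioxohexane-3,4-diyl)bis{6-[4-(benzyloxy)phenyl]-4-oxo-4H-pyran-3-carboxylate}
Product: 12 2,2''-bis[4-(benzyloxy)phenyl]-5,5'',7,7''-tetrahydroxy-8,8''-bi(4H-chromen-4-one) (4',4'''-di-O-benzylcupressuflavone; racemic axis), via hexaketone tautomer 11 (not isolated)
Conditions: 10 added to LiN(SiMe3)2 (7 equiv), THF, −78 °C, then rt (45 °C if needed); 1 M HCl
Reagents that add atoms: none
Why: The first equivalents of base remove C8–H and C8''–H, which lie between the C7 ketone and the vinylogous ester of ring C, so both ketones are tied up as enolates before any methyl group is ionized; further base then generates at C6 and C6'' the terminal carbanion of an acetoacetate-type 1,3-dianion, which adds to the ester carbonyl on C4a of its own half, expels methoxide and leaves the cyclohexene-1,3-dione 11, which enolizes at once to the 5,7-dihydroxy arene. The reaction type is the intramolecular Claisen (Dieckmann-type) condensation with aromatization, established for ortho-acetonyl aryl esters (giving 1,3-dihydroxynaphthalenes) and for β-polycarbonyl chains (giving resorcinols), and is applied here twice within one molecule with the ester of a 4-pyranone as acceptor. Each ring A closes in the 6-(enolexo)-exo-trig mode, C6 onto C5 and C6'' onto C5''. No stereocentre is created: C8 and C8'' become arene carbons, so both diastereomers of 10 converge and the axis forms as the racemate. The step needs C-acylation within each half in preference to aldol addition of C6 to the C7'' ketone (five-membered ring), closure from the C8 carbanion (four-membered on its own ester; five-membered on the other ester, where the quaternary, non-enolizable product reverts by retro-Claisen cleavage), closure of C6 onto the other ester (seven-membered) and O-acylation to an enol lactone (reopened by methoxide); adding 10 to excess base keeps both ketones enolized, and only the six-membered C-closure is made irreversible by aromatization. Because O1 already sits on C8a and the ester on C4a, the ring can grow in one direction only, so no 6- versus 8-linked isomer can arise.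

**Step 7**
Reactants: 12 2,2''-bis[4-(benzyloxy)phenyl]-5,5'',7,7''-tetrahydroxy-8,8''-bi(4H-chromen-4-one)
Product: 13 2,2''-bis[4-(benzyloxy)phenyl]-5,5''-dihydroxy-7,7''-dimethoxy-8,8''-bi(4H-chromen-4-one)
Conditions: MeI (2.3 equiv), K2CO3 (2.5 equiv), acetone/DMF, rt to 40 °C
Reagents that add atoms: iodomethane, CI
Why: Williamson ether synthesis under weak base alkylates only the acidic, unchelated 7- and 7''-hydroxyls (para to the C4 carbonyls), because the 5- and 5''-hydroxyls are locked in hydrogen bonds to the C4 carbonyls and the 4'-oxygens are benzylated.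

**Step 8**
Reactants: 13 2,2''-bis[4-(benzyloxy)phenyl]-5,5''-dihydroxy-7,7''-dimethoxy-8,8''-bi(4H-chromen-4-one)
Product: 14 5,5''-dihydroxy-2,2''-bis(4-hydroxyphenyl)-7,7''-dimethoxy-8,8''-bi(4H-chromen-4-one) (7,7''-di-O-methylcupressuflavone; racemic axis)
Conditions: H2 (1 atm), 10% Pd/C, THF/MeOH, rt
Reagents that add atoms: none
Why: Catalytic hydrogenolysis cleaves the two benzyl aryl ethers, while the aryl methyl ethers, the chromone C2–C3 double bonds and the biaryl axis are untouched at 1 atm and rt.

**Compound list**
1 | 1-(benzyloxy)-4-ethynylbenzene | C#Cc1ccc(OCc2ccccc2)cc1 | starting material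
2 | 3-[4-(benzyloxy)phenyl]prop-2-ynoic acid | OC(=O)C#Cc1ccc(OCc2ccccc2)cc1 | intermediate
3 | methyl acetoacetate (methyl 3-oxobutanoate) | COC(=O)CC(C)=O | starting material
4 | 3-[4-(benzyloxy)phenyl]prop-2-ynoyl chloride (not isolated) | O=C(Cl)C#Cc1ccc(OCc2ccccc2)cc1 | intermediate
5 | methyl 2-acetyl-5-[4-(benzyloxy)phenyl]-3-oxopent-4-ynoate (not isolated) | COC(=O)C(C(C)=O)C(=O)C#Cc1ccc(OCc2ccccc2)cc1 | intermediate
6 | methyl 6-[4-(benzyloxy)phenyl]-2-methyl-4-oxo-4H-pyran-3-carboxylate | COC(=O)c1c(C)oc(-c2ccc(OCc3ccccc3)cc2)cc1=O | intermediate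
7 | N-methoxy-N-methylacetamide | CON(C)C(C)=O | starting material
8 | methyl 6-[4-(benzyloxy)phenyl]-4-oxo-2-(2-oxopropyl)-4H-pyran-3-carboxylate | COC(=O)c1c(CC(C)=O)oc(-c2ccc(OCc3ccccc3)cc2)cc1=O | intermediate
9 | methyl 6-[4-(benzyloxy)phenyl]-2-(1-bromo-2-oxopropyl)-4-oxo-4H-pyran-3-carboxylate (racemic) | COC(=O)c1c(C(Br)C(C)=O)oc(-c2ccc(OCc3ccccc3)cc2)cc1=O | intermediate
10 | dimethyl 2,2'-(2,5-dioxohexane-3,4-diyl)bis{6-[4-(benzyloxy)phenyl]-4-oxo-4H-pyran-3-carboxylate}, meso/racemic mixture at the two CH centres | CC(=O)C(c1oc(-c2ccc(OCc3ccccc3)cc2)cc(=O)c1C(=O)OC)C(C(C)=O)c1oc(-c2ccc(OCc3ccccc3)cc2)cc(=O)c1C(=O)OC | intermediate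
11 | non-aromatic 5,7-dioxo tautomer of 12 (not isolated): 2,2''-bis[4-(benzyloxy)phenyl]-6H,6''H-8,8''-bichromene-4,4'',5,5'',7,7''(8H,8''H)-hexone, C6 and C6'' as CH2, C8 and C8'' as CH (diastereomer mixture) | O=C1CC(=O)c2c(oc(-c3ccc(OCc4ccccc4)cc3)cc2=O)C1C1C(=O)CC(=O)c2c1oc(-c1ccc(OCc3ccccc3)cc1)cc2=O | intermediate
12 | 2,2''-bis[4-(benzyloxy)phenyl]-5,5'',7,7''-tetrahydroxy-8,8''-bi(4H-chromen-4-one), racemic axis | Oc1cc(O)c2c(=O)cc(-c3ccc(OCc4ccccc4)cc3)oc2c1-c1c(O)cc(O)c2c(=O)cc(-c3ccc(OCc4ccccc4)cc3)oc12 | intermediate
13 | 2,2''-bis[4-(benzyloxy)phenyl]-5,5''-dihydroxy-7,7''-dimethoxy-8,8''-bi(4H-chromen-4-one), racemic axis | COc1cc(O)c2c(=O)cc(-c3ccc(OCc4ccccc4)cc3)oc2c1-c1c(OC)cc(O)c2c(=O)cc(-c3ccc(OCc4ccccc4)cc3)oc12 | intermediate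
14 | 5,5''-dihydroxy-2,2''-bis(4-hydroxyphenyl)-7,7''-dimethoxy-8,8''-bi(4H-chromen-4-one), racemic axis | COc1cc(O)c2c(=O)cc(-c3ccc(O)cc3)oc2c1-c1c(OC)cc(O)c2c(=O)cc(-c3ccc(O)cc3)oc12 | target

**Step count and risks**
Total steps: 8. Longest linear sequence: 8 steps (1, 2, 6, 8, 9, 10, 12, 13, 14). Compound 8 enters step 5 a second time as the enolate partner, and compounds 3 and 7 enter as purchased reagents.

Steps most likely to fail, riskiest first:

Step 6. The ester carbonyl on C4a shares the negative charge of the neighbouring C8 enolate and is therefore a weak electrophile. Ring closure may then be slower than aldol addition between the two halves, than enol-lactone formation, or than attack of liberated methoxide on ring C. The two adjacent enolates may also fail to reach the rotamer needed for closure. The fallback forms ring A on the monomer, where neither a second half nor a fourfold anion exists, and makes the axis last by aryl–aryl coupling. It sets out from 8. LiN(SiMe3)2 (3.5 equiv) in THF, −78 °C to rt, should give 2-[4-(benzyloxy)phenyl]-5,7-dihydroxy-4H-chromen-4-one F1. Exhaustive methylation (excess MeI, K2CO3, DMF, 60 °C) should give 2-[4-(benzyloxy)phenyl]-5,7-dimethoxy-4H-chromen-4-one F2. Electrophilic iodination of the 5,7-dialkoxy ring A (I2, AgOAc, CH2Cl2, rt) is expected at C8 and should give 2-[4-(benzyloxy)phenyl]-8-iodo-5,7-dimethoxy-4H-chromen-4-one F3. Ullmann homocoupling (activated Cu powder, DMF, 150 °C) should give 2,2''-bis[4-(benzyloxy)phenyl]-5,5'',7,7''-tetramethoxy-8,8''-bi(4H-chromen-4-one) F4. BCl3 with pentamethylbenzene in CH2Cl2, −78 to 0 °C, should cleave the two chelation-activated 5-methyl ethers and both benzyl ethers while sparing the 7-methyl ethers, and returns to the route at 14.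

Step 5. The enolate may attack bromine instead of carbon, and the enolate of the product may then be brominated and lose HBr to an ene-dione. Substitution at the hindered secondary carbon may be slow and give way to O-alkylation. Unconsumed enolate may begin to cyclize on warming. The fallback makes the bond by one-electron oxidation, so that no alkyl halide takes part and no substitution at a crowded carbon is needed. It sets out from 8. The lithium enolate (LiN(SiMe3)2, 1.0 equiv, THF, −78 °C) is added to anhydrous divalent copper chloride CuCl2 (1.1 equiv) in DMF at −78 °C and warmed to 0 °C. This oxidative homocoupling of a ketone enolate through radical dimerization is a standard 1,4-diketone synthesis and returns to the route at 10; no compound outside the compound list is made on this way (F0).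

Step 3. The stabilized dienolate may add too slowly to the amide, proton transfer to the amide may cap conversion, or collapse of the adduct before the quench may expose the new ketone to base and start ring closure early. The fallback avoids carbanions altogether. It sets out from 6. Heating with N,N-dimethylacetamide dimethyl acetal (toluene or neat, 100 °C) should condense the active 2-methyl group to the push–pull enamine methyl 6-[4-(benzyloxy)phenyl]-2-[(1E)-2-(dimethylamino)prop-1-en-1-yl]-4-oxo-4H-pyran-3-carboxylate F5 (amide acetal enamination of an active methyl group). Mild hydrolysis (aq. AcOH, THF, rt) then returns to the route at 8.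

**Further compounds**
F1 | step 6 | 2-[4-(benzyloxy)phenyl]-5,7-dihydroxy-4H-chromen-4-one | O=c1cc(-c2ccc(OCc3ccccc3)cc2)oc2cc(O)cc(O)c12
F2 | step 6 | 2-[4-(benzyloxy)phenyl]-5,7-dimethoxy-4H-chromen-4-one | COc1cc(OC)c2c(=O)cc(-c3ccc(OCc4ccccc4)cc3)oc2c1
F3 | step 6 | 2-[4-(benzyloxy)phenyl]-8-iodo-5,7-dimethoxy-4H-chromen-4-one | COc1cc(OC)c2c(=O)cc(-c3ccc(OCc4ccccc4)cc3)oc2c1I
F4 | step 6 | 2,2''-bis[4-(benzyloxy)phenyl]-5,5'',7,7''-tetramethoxy-8,8''-bi(4H-chromen-4-one), racemic axis | COc1cc(OC)c2c(=O)cc(-c3ccc(OCc4ccccc4)cc3)oc2c1-c1c(OC)cc(OC)c2c(=O)cc(-c3ccc(OCc4ccccc4)cc3)oc12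
F0 | step 5 | none | none
F5 | step 3 | methyl 6-[4-(benzyloxy)phenyl]-2-[(1E)-2-(dimethylamino)prop-1-en-1-yl]-4-oxo-4H-pyran-3-carboxylate | COC(=O)c1c(/C=C(\C)N(C)C)oc(-c2ccc(OCc3ccccc3)cc2)cc1=O
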